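**Plan**
- Retrosynthesis: ring D is cut at C13–C16 (ketyl–alkyne closure, with C17 from a one-carbon homologation). The 19,20-lactone is traced back to a temporary C7–O–C20 lactone, the C2 hydroxyl to a C3 ketone through the C2=C3 alkene, and the C13 ketone to a C11=C12 alkene.
- The core is then cut at C9–C10 and C4–C5 in one oxidative radical bicyclization. Before that, C5=C10 (ring-closing metathesis), the C7–O–C20 ester bond and C6–C8 (Ireland–Claisen) are cut.
- Forward: ring C (Birch) → C8 and C6 (Claisen) → temporary lactone ring (ester, metathesis) → rings A and B together (key step) → C13 oxidation and C3-to-C2 oxygen shift → alkyne arm and lactone switch → ring D → acid.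
- Enabling feature: C4 carries a methyl and a carboxyl, so with a C3 oxo group it is the α-carbon of a β-keto ester, placed 6-endo to C5=C10. C10 lies 5-exo to C9 of the ring C alkene. C7 and C20 sit 1,3 across C5 on ring B and can be tied as a lactone that fixes C5, C10 and the trans A/B fusion.
- Stereochemistry: CBS reduction sets C11; the Claisen relays it to C8 and C6; the lactone-controlled cascade sets C5, C4, C10 and C9; hydroboration sets C2; methoxide equilibration corrects C6; C13 follows from the bridge.

Key step: step 10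

Remark: atom numbers are those of the gibberellane skeleton (C1–C20), α is the face of C20 and β the face of H-5 and H-9; the C7 ester on C6 is assumed to be more stable trans to the quaternary C4 (the natural 6β position).

**Step 1**
Reactants: 1 2-(3-methoxyphenyl)ethan-1-ol
Product: 3 3-(2-hydroxyethyl)cyclohex-2-en-1-one, via dienol ether 2 (not isolated)
Conditions: Li, NH3(l), t-BuOH, THF, −78 to −33 °C; then 2 M HCl, THF, rt
Reagents that add atoms: water, O
Why: Birch reduction of a 3-alkylanisole should give the 1-methoxy-5-alkylcyclohexa-1,4-diene, and aqueous acid should hydrolyse the enol ether and move the alkene into conjugation; no stereocenter is formed.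

**Step 2**
Reactants: 3 3-(2-hydroxyethyl)cyclohex-2-en-1-one
Product: 4 3-[2-(tert-butyldiphenylsilyloxy)ethyl]cyclohex-2-en-1-one
Conditions: t-BuPh2SiCl, imidazole, DMF, 0 °C to rt
Reagents that add atoms: tert-butyl(chloro)diphenylsilane, CC(C)(C)[Si](Cl)(c1ccccc1)c1ccccc1
Why: Silylation of the primary alcohol gives a hindered silyl ether that should survive the later amide bases, acetic acid and Lewis acid and be removed by fluoride in step 17 while the temporary lactone is still closed.

**Step 3**
Reactants: 4 3-[2-(tert-butyldiphenylsilyloxy)ethyl]cyclohex-2-en-1-one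
Product: 5 (1R)-3-[2-(tert-butyldiphenylsilyloxy)ethyl]cyclohex-2-en-1-ol
Conditions: (S)-2-methyl-CBS-oxazaborolidine (10 mol %), BH3·SMe2, THF, −20 °C
Reagents that add atoms: none
Why: Corey–Bakshi–Shibata reduction, with the alkenyl arm of the enone acting as the large group, should deliver the (R)-allylic alcohol; this C11 carbinol is the source of absolute configuration.

**Step 4**
Reactants: 5 (1R)-3-[2-(tert-butyldiphenylsilyloxy)ethyl]cyclohex-2-en-1-ol; 6 but-3-enoic acid
Product: 7 (1R)-3-[2-(tert-butyldiphenylsilyloxy)ethyl]cyclohex-2-en-1-yl but-3-enoate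
Conditions: DCC, DMAP (5 mol %), CH2Cl2, 0 °C
Reagents that add atoms: none
Why: Steglich esterification at low temperature should acylate the allylic alcohol without touching the carbinol center and with little alkene migration in the butenoate.

**Step 5**
Reactants: 7 (1R)-3-[2-(tert-butyldiphenylsilyloxy)ethyl]cyclohex-2-en-1-yl but-3-enoate
Product: 10 (2R)-2-{(1R)-1-[2-(tert-butyldiphenylsilyloxy)ethyl]cyclohex-2-en-1-yl}but-3-enoic acid, via silyl ketene acetal 8 (not isolated), via trimethylsilyl ester 9 (not isolated)
Conditions: LiN(i-Pr)2 (LDA), TMSCl, Et3N, THF, −78 to 55 °C; then 1 M HCl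
Reagents that add atoms: chlorotrimethylsilane, C[Si](C)(C)Cl (silicon stays only in 8 and 9)
Why: Ireland–Claisen rearrangement should form C6–C8 on the ring face that carried the C11 oxygen, making the quaternary C8 by chirality transfer and leaving the C9=C11 alkene; the (E)-silyl ketene acetal through a chair transition state sets C6, and the (Z)-isomer through a boat would converge on the same epimer.

**Step 6**
Reactants: 11 2-methylidenepropane-1,3-diol; 12 triethyl orthoacetate
Product: 14 5-methylideneoxan-2-one, via hydroxy ester 13 (not isolated)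
Conditions: 11 (3 equiv), EtCO2H (cat.), 130 °C with removal of EtOH; then TsOH (cat.), toluene, reflux
Reagents that add atoms: none
Why: Johnson–Claisen rearrangement of the allylic diol should give ethyl 4-(hydroxymethyl)pent-4-enoate, which lactonizes under acid; excess diol suppresses a second rearrangement.

**Step 7**
Reactants: 14 5-methylideneoxan-2-one; 15 methyl propanoate
Product: 16 methyl 6-(hydroxymethyl)-2-methyl-3-oxohept-6-enoate
Conditions: 15 and LiN(i-Pr)2 (2.2 equiv each), THF, −78 °C; then 14, −78 to −30 °C; AcOH quench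
Reagents that add atoms: none
Why: Claisen-type acylation of the propanoate enolate by the lactone should open the ring to the δ-hydroxy β-keto ester, which carries C1–C4, C10, C18, C19 and C20; the second equivalent of enolate is consumed by the acidic product.

**Step 8**
Reactants: 10 (2R)-2-{(1R)-1-[2-(tert-butyldiphenylsilyloxy)ethyl]cyclohex-2-en-1-yl}but-3-enoic acid; 16 methyl 6-(hydroxymethyl)-2-methyl-3-oxohept-6-enoate
Product: 17 diene ester
Conditions: PPh3, DIAD, THF, 0 °C to rt
Reagents that add atoms: none
Why: Mitsunobu esterification uses the acid as the nucleophile, so the doubly activated C6 is not epimerized, and the carboxylic acid outcompetes the β-keto ester as pronucleophile; this forms the C7–O–C20 ester bond.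

**Step 9**
Reactants: 17 diene ester
Product: 18 dihydropyranone keto ester
Conditions: second-generation Grubbs catalyst RuCl2(=CHPh)(H2IMes)(PCy3) (5 mol %), 1,4-benzoquinone (10 mol %), CH2Cl2, 40 °C
Reagents that add atoms: none
Why: Ring-closing metathesis of the vinyl and 1,1-disubstituted alkenes should give the six-membered β,γ-unsaturated lactone with the C5=C10 alkene, fixing C6 and C20 cis on it; benzoquinone suppresses alkene migration and the ring C alkene is inert.

**Step 10**
Reactants: 18 dihydropyranone keto ester
Product: 19 tetracyclic keto lactone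
Conditions: Mn(OAc)3·2H2O (2.5 equiv), Cu(OAc)2·H2O (0.2 equiv), degassed AcOH, 35 °C
Reagents that add atoms: none
Why: Mn(OAc)3 should oxidize the enolized α-methyl β-keto ester to the C4 radical, which adds 6-endo-trig to C5 of the lactone alkene to close ring A and leave a tertiary radical at C10; that radical closes ring B by 5-exo-trig attack on C9 of the ring C alkene, forming the C9–C10 bond, and the secondary C11 radical is taken by Cu(OAc)2 to an alkylcopper species that loses H-12 to give the C11=C12 alkene. The closest known reaction type is the Mn(OAc)3/Cu(OAc)2 oxidative free-radical tandem cyclization of unsaturated α-alkyl β-keto esters, known to give trans-fused podocarpane-type rings. C5 is set because C4 must approach the lactone alkene anti to the bulky C8 group on the neighbouring C6, and C4 follows from the usual chair transition state with the ester axial (cis to C20) and the methyl equatorial. C10 is set by the temporary lactone: C9 is tied to C6 through C8 and can only reach the face of C10 on which the C6–C8 bond lies, which gives a bridged 3-oxabicyclo[3.2.1]octan-2-one and with it the trans A/B fusion with C20 on the α face; C9 follows from the cis B/C fusion forced by the one-atom tether. The step needs 6-endo over 5-exo closure (secured by the fully substituted C10), ring closure faster than oxidation of the tertiary C10 radical (the copper salt is kept catalytic), and elimination toward C12 and not C9 (H-9 is flanked by two quaternary carbons).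

**Step 11**
Reactants: 19 tetracyclic keto lactone
Product: 20 enone
Conditions: Rh2(cap)4 [dirhodium tetrakis(caprolactamate)] (1 mol %), t-BuOOH (70% aq., 5 equiv), 1,2-dichloroethane, 40 °C
Reagents that add atoms: tert-butyl hydroperoxide, CC(C)(C)OO
Why: Catalytic allylic oxidation should abstract hydrogen from C13, the only secondary allylic position (the other allylic hydrogen, H-9, is tertiary and buried between C8 and C10), and cap the allyl radical at the less hindered C13 end to give the C11=C12–C13=O enone.

**Step 12**
Reactants: 20 enone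
Product: 21 diketone
Conditions: H2 (1 atm), Pd on carbon (10%), EtOAc, rt
Reagents that add atoms: none
Why: Heterogeneous hydrogenation should saturate the only C=C bond and leave both ketones, the esters, the lactone and the silyl ether.

**Step 13**
Reactants: 21 diketone
Product: 22 C13 ketal
Conditions: (TMSOCH2)2 (1.5 equiv), TMSOTf (5 mol %), CH2Cl2, −78 to −20 °C
Reagents that add atoms: 1,2-bis(trimethylsilyloxy)ethane, C[Si](C)(C)OCCO[Si](C)(C)C
Why: TMSOTf-catalysed ketalization should select the unhindered C13 cyclohexanone over the C3 ketone, which is flanked by the quaternary C4 and deactivated as a β-keto ester.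

**Step 14**
Reactants: 22 C13 ketal
Product: 23 enol triflate
Conditions: KN(SiMe3)2 (1.3 equiv), THF, −78 °C; then PhNTf2, −78 to 0 °C
Reagents that add atoms: N-phenylbis(trifluoromethanesulfonimide), O=S(=O)(N(c1ccccc1)S(=O)(=O)C(F)(F)F)C(F)(F)F
Why: The C3 ketone can enolize only toward C2 (C4 is quaternary), and H-6 is a bridgehead hydrogen of the temporary lactone and cannot be removed, so O-triflation should give the C2=C3 enol triflate alone.

**Step 15**
Reactants: 23 enol triflate
Product: 24 C2=C3 alkene
Conditions: Pd(OAc)2 (5 mol %), PPh3 (10 mol %), HCO2H, Bu3N, DMF, 60 °C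
Reagents that add atoms: none
Why: Palladium-catalysed formate reduction of enol triflates should replace the triflate by hydrogen without moving the alkene.

**Step 16**
Reactants: 24 C2=C3 alkene
Product: 26 2β-alcohol, via alkylborane 25 (not isolated)
Conditions: 9-BBN dimer, THF, 65 °C; then 30% H2O2, aq. NaOAc, 0 °C to rt
Reagents that add atoms: 9-borabicyclo[3.3.1]nonane, B1C2CCCC1CCC2 (boron stays only in 25); hydrogen peroxide, OO
Why: Hydroboration–oxidation with a bulky borane should place boron on C2, the alkene carbon remote from the quaternary C4, and from the β face, because the α face is covered by the axial C19 ester and C20; oxidation with retention gives the equatorial 2β-hydroxyl.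

**Step 17**
Reactants: 26 2β-alcohol
Product: 27 diol lactone
Conditions: Bu4NF (1.2 equiv), AcOH (1.2 equiv), THF, 0 °C to rt
Reagents that add atoms: none
Why: Buffered fluoride desilylation should free the primary C16 hydroxyl without opening the temporary lactone; C7 is still held in that lactone on the face opposite to the arm, so the freed alcohol has no ester to close on.

**Step 18**
Reactants: 27 diol lactone
Product: 28 aldehyde lactone
Conditions: TEMPO (10 mol %), PhI(OAc)2 (1.2 equiv), CH2Cl2, rt
Reagents that add atoms: none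
Why: The oxoammonium oxidation is selective for the primary C16 alcohol and should leave the secondary 2β-hydroxyl.

**Step 19**
Reactants: 28 aldehyde lactone
Product: 31 alkynyl ketone, via alkyne lactone 29 (not isolated), via alkyne diester 30 (not isolated)
Conditions: dimethyl (1-diazo-2-oxopropyl)phosphonate (1.5 equiv), K2CO3, MeOH, 0 °C to rt; then NaOMe (5 equiv), 65 °C; then 2 M HCl, THF, rt
Reagents that add atoms: dimethyl (1-diazo-2-oxopropyl)phosphonate, COP(=O)(OC)C(=[N+]=[N-])C(C)=O; methanol, CO; water, O
Why: Ohira–Bestmann homologation converts the aldehyde to the terminal alkyne and supplies C17, methoxide in the same solvent then opens the temporary lactone to the C7 methyl ester and equilibrates C6 to the ester trans to C4, and acid closes the C20 hydroxyl onto the 1,3-diaxial C19 ester (lactonization) and hydrolyses the ketal; because the arm is already an alkyne and C13 is still a ketal during the basic stages, neither a lactone between C16 and C7 nor an aldol between C13 and C16 can form.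

**Step 20**
Reactants: 31 alkynyl ketone
Product: 32 methyl ester of the target gibberellin
Conditions: SmI2 (3 equiv), HMPA, t-BuOH, THF, 0 °C
Reagents that add atoms: none
Why: Ketyl–alkyne reductive cyclization (5-exo-dig) from the C13 ketyl onto C16 should close ring D, giving the bridgehead tertiary alcohol and the exocyclic methylene in one step; the C13 configuration is fixed by the bridge from C8, and esters and the lactone are inert to SmI2 without a stronger activator.

**Step 21**
Reactants: 32 methyl ester of the target gibberellin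
Product: 33 target gibberellin
Conditions: 2 M NaOH, MeOH/H2O, 70 °C; then 1 M HCl to pH 3
Reagents that add atoms: sodium hydroxide, [Na+].[OH-]
Why: Saponification cleaves the hindered C7 methyl ester (the δ-lactone opens and re-closes on acidification, as is usual for 19,20-lactones), and C6 stays in its thermodynamically preferred configuration.

**Compound list**
1 | 2-(3-methoxyphenyl)ethan-1-ol | COc1cccc(CCO)c1 | starting material
2 | 2-(5-methoxycyclohexa-1,4-dien-1-yl)ethan-1-ol | COC1=CCC=C(CCO)C1 | intermediate
3 | 3-(2-hydroxyethyl)cyclohex-2-en-1-one | O=C1C=C(CCO)CCC1 | intermediate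
4 | 3-[2-(tert-butyldiphenylsilyloxy)ethyl]cyclohex-2-en-1-one | O=C1C=C(CCO[Si](c2ccccc2)(c2ccccc2)C(C)(C)C)CCC1 | intermediate
5 | (1R)-3-[2-(tert-butyldiphenylsilyloxy)ethyl]cyclohex-2-en-1-ol | O[C@@H]1CCCC(CCO[Si](c2ccccc2)(c2ccccc2)C(C)(C)C)=C1 | intermediate
6 | but-3-enoic acid | C=CCC(=O)O | starting material
7 | (1R)-3-[2-(tert-butyldiphenylsilyloxy)ethyl]cyclohex-2-en-1-yl but-3-enoate | C=CCC(=O)O[C@@H]1CCCC(CCO[Si](c2ccccc2)(c2ccccc2)C(C)(C)C)=C1 | intermediate
8 | (E)-trimethylsilyl ketene acetal of 7 (vinyl group trans to OSiMe3) | C=C/C=C(/O[Si](C)(C)C)O[C@@H]1CCCC(CCO[Si](c2ccccc2)(c2ccccc2)C(C)(C)C)=C1 | intermediate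
9 | trimethylsilyl ester of acid 10 | CC(C)(C)[Si](c1ccccc1)(c1ccccc1)OCC[C@@]2(CCCC=C2)[C@@H](C=C)C(=O)O[Si](C)(C)C | intermediate
10 | (2R)-2-{(1R)-1-[2-(tert-butyldiphenylsilyloxy)ethyl]cyclohex-2-en-1-yl}but-3-enoic acid | CC(C)(C)[Si](c1ccccc1)(c1ccccc1)OCC[C@@]2(CCCC=C2)[C@@H](C=C)C(=O)O | intermediate
11 | 2-methylidenepropane-1,3-diol | C=C(CO)CO | starting material
12 | triethyl orthoacetate | CC(OCC)(OCC)OCC | starting material
13 | ethyl 4-(hydroxymethyl)pent-4-enoate | C=C(CO)CCC(=O)OCC | intermediate
14 | 5-methylideneoxan-2-one | C=C1CCC(=O)OC1 | intermediate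
15 | methyl propanoate | CCC(=O)OC | starting material
16 | methyl 6-(hydroxymethyl)-2-methyl-3-oxohept-6-enoate (racemic at the α-carbon) | COC(=O)C(C)C(=O)CCC(=C)CO | intermediate
17 | ester of acid 10 with the primary alcohol of 16 (both epimers at C4) | CC(C)(C)[Si](c1ccccc1)(c1ccccc1)OCC[C@@]2(CCCC=C2)[C@@H](C=C)C(=O)OCC(=C)CCC(=O)C(C)C(=O)OC | intermediate
18 | (3R)-3,6-dihydro-2H-pyran-2-one carrying at C3 the (1R)-1-[2-(tert-butyldiphenylsilyloxy)ethyl]cyclohex-2-en-1-yl group and at C5 the 4-methoxycarbonyl-3-oxopentyl chain (both epimers at C4) | CC(C)(C)[Si](c1ccccc1)(c1ccccc1)OCC[C@@]2(CCCC=C2)[C@H]3C=C(CCC(=O)C(C)C(=O)OC)COC3=O | intermediate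
19 | rings A, B and C with the temporary C7–O–C20 δ-lactone (C7 on the α face of C6): C3 ketone, C4 β-methyl and α-CO2Me, H-5β, H-9β, C20 α, C11=C12 alkene, 2-(tert-butyldiphenylsilyloxy)ethyl arm on the β face of C8 | CC(C)(C)[Si](c1ccccc1)(c1ccccc1)OCC[C@]23CCC=C[C@H]2[C@]15COC(=O)[C@@H]3[C@@H]5[C@](C)(C(=O)OC)C(=O)CC1 | intermediate
20 | as 19 with a C13 ketone conjugated to C11=C12 | CC(C)(C)[Si](c1ccccc1)(c1ccccc1)OCC[C@]23CC(=O)C=C[C@H]2[C@]15COC(=O)[C@@H]3[C@@H]5[C@](C)(C(=O)OC)C(=O)CC1 | intermediate
21 | 3,13-diketone, ring C saturated | CC(C)(C)[Si](c1ccccc1)(c1ccccc1)OCC[C@]23CC(=O)CC[C@H]2[C@]15COC(=O)[C@@H]3[C@@H]5[C@](C)(C(=O)OC)C(=O)CC1 | intermediate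
22 | 13-(ethylene ketal) of 21 | CC(C)(C)[Si](c1ccccc1)(c1ccccc1)OCC[C@]23CC4(OCCO4)CC[C@H]2[C@]15COC(=O)[C@@H]3[C@@H]5[C@](C)(C(=O)OC)C(=O)CC1 | intermediate
23 | C2=C3 enol triflate (OTf on C3) | CC(C)(C)[Si](c1ccccc1)(c1ccccc1)OCC[C@]23CC4(OCCO4)CC[C@H]2[C@]15COC(=O)[C@@H]3[C@@H]5[C@](C)(C(=O)OC)C(OS(=O)(=O)C(F)(F)F)=CC1 | intermediate
24 | C2=C3 alkene | CC(C)(C)[Si](c1ccccc1)(c1ccccc1)OCC[C@]23CC4(OCCO4)CC[C@H]2[C@]15COC(=O)[C@@H]3[C@@H]5[C@](C)(C(=O)OC)C=CC1 | intermediate
25 | 2β-(9-borabicyclo[3.3.1]nonan-9-yl) adduct of 24 | CC(C)(C)[Si](c1ccccc1)(c1ccccc1)OCC[C@]23CC4(OCCO4)CC[C@H]2[C@]15COC(=O)[C@@H]3[C@@H]5[C@](C)(C(=O)OC)C[C@@H](B6C7CCCC6CCC7)C1 | intermediate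
26 | 2β-alcohol with the temporary 7,20-lactone, C19 methyl ester, 13-ketal and silyl ether | CC(C)(C)[Si](c1ccccc1)(c1ccccc1)OCC[C@]23CC4(OCCO4)CC[C@H]2[C@]15COC(=O)[C@@H]3[C@@H]5[C@](C)(C(=O)OC)C[C@@H](O)C1 | intermediate
27 | 2β,16-diol with the temporary 7,20-lactone, C19 methyl ester and 13-ketal | OCC[C@]23CC4(OCCO4)CC[C@H]2[C@]15COC(=O)[C@@H]3[C@@H]5[C@](C)(C(=O)OC)C[C@@H](O)C1 | intermediate
28 | as 27 with the arm oxidized to the C16 aldehyde | O=CC[C@]23CC4(OCCO4)CC[C@H]2[C@]15COC(=O)[C@@H]3[C@@H]5[C@](C)(C(=O)OC)C[C@@H](O)C1 | intermediate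
29 | as 27 with a prop-2-yn-1-yl arm (C15–C16≡C17) on C8 in place of the hydroxyethyl arm | C#CC[C@]23CC4(OCCO4)CC[C@H]2[C@]15COC(=O)[C@@H]3[C@@H]5[C@](C)(C(=O)OC)C[C@@H](O)C1 | intermediate
30 | 7,19-dimethyl diester, 2β,20-diol, 13-ketal, prop-2-yn-1-yl arm, C7 ester on the natural β face of C6 | C#CC[C@]23CC4(OCCO4)CC[C@H]2[C@]1(CO)C[C@H](O)C[C@@](C)(C(=O)OC)[C@H]1[C@@H]3C(=O)OC | intermediate
31 | 19,20-lactone, C7 methyl ester, 2β-hydroxyl, C13 ketone, prop-2-yn-1-yl arm on C8 | C#CC[C@]23CC(=O)CC[C@H]2[C@]12COC(=O)[C@](C)(C[C@@H](O)C1)[C@H]2[C@@H]3C(=O)OC | intermediate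
32 | 7-methyl ester of the target gibberellin | C=C1C[C@]23C[C@@]1(O)CC[C@H]2[C@]12COC(=O)[C@](C)(C[C@@H](O)C1)[C@H]2[C@@H]3C(=O)OC | intermediate
33 | target gibberellin: 2β,13,20-trihydroxygibberell-16-ene-7,19-dioic acid 19,20-lactone | C=C1C[C@]23C[C@@]1(O)CC[C@H]2[C@]12COC(=O)[C@](C)(C[C@@H](O)C1)[C@H]2[C@@H]3C(=O)O | target

**Step count**
Total: 21 steps. Longest linear sequence: 19 steps (steps 1–5 and 8–21).

**Steps most likely to fail**

Step 10. The tertiary C10 radical may be oxidized by the copper or manganese salt before the slower, sterically demanding closure onto C9, or facial control at C4 may erode. The fallback sets out from 18 and returns at 19, and replaces the metal-oxidant cascade by an iodine-atom-transfer chain followed by a separate elimination. Iodination at C4 (N-iodosuccinimide, cat. Mg(ClO4)2, EtOAc) should give the α-iodo keto ester F1. Irradiation with Bu3SnSnBu3 (10 mol %) in benzene at 80 °C should run the same two ring closures with no oxidant present, a slow-closing C10 radical being stored only reversibly as its iodide, to give the C11 iodide F2. DBU in toluene at 80 °C should then remove HI toward C12 to give 19.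

Step 5. The C6 configuration may erode through mixed dienolate geometry or chair/boat leakage in the rearrangement. The fallback sets out from 5 and returns at 10, and uses a saturated ester whose enolate geometry is reliably controlled, unveiling the vinyl group afterwards. Esterification of 5 with 4-(phenylselanyl)butanoic acid (DCC, DMAP) should give the selenide ester F3. Ireland–Claisen rearrangement (LDA, TMSCl, THF, −78 to 55 °C) should give the selenide acid F4. Oxidation with H2O2 and pyridine at 0 °C and selenoxide syn-elimination should give 10.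

Step 11. The allylic radical may be captured at C11 (transposed enone), or other C–H bonds may be attacked. The fallback sets out from 19 and returns at 20, and uses a pericyclic oxidation that cannot shift the alkene. SeO2 (cat.) with t-BuOOH in CH2Cl2 should hydroxylate C13 by an ene/[2,3] sequence to the allylic alcohol F5, and MnO2 in CH2Cl2 should oxidize it to 20.

**Further compounds**
F1 | step 10 | α-iodo keto ester (iodine on C4 of 18) | CC(C)(C)[Si](c1ccccc1)(c1ccccc1)OCC[C@@]2(CCCC=C2)[C@H]3C=C(CCC(=O)C(C)(I)C(=O)OC)COC3=O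
F2 | step 10 | C11 iodide (11,12-dihydro-11-iodo analogue of 19, either C11 epimer) | CC(C)(C)[Si](c1ccccc1)(c1ccccc1)OCC[C@]23CCCC(I)[C@H]2[C@]15COC(=O)[C@@H]3[C@@H]5[C@](C)(C(=O)OC)C(=O)CC1
F3 | step 5 | (1R)-3-[2-(tert-butyldiphenylsilyloxy)ethyl]cyclohex-2-en-1-yl 4-(phenylselanyl)butanoate | O=C(CCC[Se]c1ccccc1)O[C@@H]1CCCC(CCO[Si](c2ccccc2)(c2ccccc2)C(C)(C)C)=C1
F4 | step 5 | (2R)-4-(phenylselanyl)-2-{(1R)-1-[2-(tert-butyldiphenylsilyloxy)ethyl]cyclohex-2-en-1-yl}butanoic acid | CC(C)(C)[Si](c1ccccc1)(c1ccccc1)OCC[C@@]2(CCCC=C2)[C@@H](CC[Se]c1ccccc1)C(=O)O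
F5 | step 11 | C13 allylic alcohol of 19 (either C13 epimer) | CC(C)(C)[Si](c1ccccc1)(c1ccccc1)OCC[C@]23CC(O)C=C[C@H]2[C@]15COC(=O)[C@@H]3[C@@H]5[C@](C)(C(=O)OC)C(=O)CC1
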